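**Retrosynthetic overview**

1. The aryl ether C11–O is made last but two, by Mitsunobu coupling of isofraxidin with a 9βH-drim-7-en-11-ol; the C3 ketone is carried as a 3β-silyloxy stereocentre that steers the cyclization and is oxidized in the final step.
2. C9–C11 (with 9β-H) comes from a [2,3]-Wittig–Still shift that hands the 7α-oxygen of an 8-en-7α-ol over to C9; that alcohol comes from the ring B enone by epoxidation and Wharton transposition.
3. Key disconnection: the bicyclic 7-en-9-one goes back to an acyclic keto-enal. One base-mediated Michael/aldol-condensation cascade closes ring A (C1, C2, C3, C4, C5, C10) through C5–C10 first and ring B (C5, C6, C7, C8, C9, C10) through C7=C8 second.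
4. Enabling feature: C9, the ring B carbon that later carries C11, lies between the quaternary ring-fusion carbon C10 and the methyl-bearing alkene carbon C8. A ketone at C9 therefore makes C10 and C8 the two α-carbons of one carbonyl, matched to the enal C5=C6–C7H=O; the C4 gem-dimethyl carbon next to C5 blocks enal enolization and favours ring closure.
5. The keto-enal comes from pentan-3-one (enolate alkylation), an asymmetric reverse prenylation (C3 carbinol, C4, C5), ozonolysis and a Wittig two-carbon extension.

Key step: step 7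

Remarks on the chemistry:
- Drimane numbering is used for all intermediates (C3 oxygenated, C4 gem-dimethyl, C5/C10 ring fusion, C8 methyl-bearing, C9 carries C11). TBS = tert-butyldimethylsilyl, Ipc = isopinocampheyl.
- Compounds 3 to 10 are mixtures of epimers at the methyl-bearing carbon α to the ethyl ketone (future C10). This centre is planarized in step 7, so the mixture converges.
- The (S) configuration at C3 in step 3 is assigned by analogy with allylborations by the same borane family; the antipodal borane would give the enantiomeric series.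

**Route**

Step 1
Reactants: 1 pentan-3-one; 2 2-(2-bromoethyl)-1,3-dioxolane
Product: 3 6-(1,3-dioxolan-2-yl)-4-methylhexan-3-one (racemic)
Conditions: LiN(i-Pr)2, THF, −78 °C; then 2, DMPU, −78 → 23 °C
Reagents that add atoms: none
Why: SN2 alkylation of the lithium enolate of a symmetrical ketone with a primary bromide attaches C1–C3 as a masked aldehyde; the new stereocentre does not matter because it is planarized in step 7.

Step 2
Reactants: 3 6-(1,3-dioxolan-2-yl)-4-methylhexan-3-one
Product: 4 4-methyl-5-oxoheptanal (racemic)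
Conditions: 1 M HCl, THF, 23 °C
Reagents that add atoms: water, O
Why: Acid-catalysed acetal hydrolysis frees the aldehyde, and the mild conditions should keep the δ-keto aldehyde from condensing with itself.

Step 3
Reactants: 4 4-methyl-5-oxoheptanal
Product: 6 (7S)-7-hydroxy-4,8,8-trimethyldec-9-en-3-one (both C4 epimers), via borinate ester 5 (not isolated)
Conditions: (+)-Ipc2BH [from (−)-α-pinene], 3-methylbuta-1,2-diene, THF, −25 → 0 °C; then 4, Et2O, −78 °C; then NaOH, H2O2, 0 → 23 °C
Reagents that add atoms: B-(3-methylbut-2-en-1-yl)bis(isopinocampheyl)borane, CC(C)=CCB([C@H]1C[C@H]2C[C@@H]([C@@H]1C)C2(C)C)[C@H]1C[C@H]2C[C@@H]([C@@H]1C)C2(C)C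
Why: Asymmetric reverse prenylation (allylboration through a closed chair transition state with γ-attack of the prenyl unit) should add only to the aldehyde at −78 °C, form the C3–C4 bond with the gem-dimethyl group and set the C3 carbinol as S by reagent control (Re-face delivery by the (−)-α-pinene-derived borane).

Step 4
Reactants: 6 (7S)-7-hydroxy-4,8,8-trimethyldec-9-en-3-one
Product: 7 (7S)-7-[(tert-butyldimethylsilyl)oxy]-4,8,8-trimethyldec-9-en-3-one
Conditions: TBSOTf, 2,6-lutidine, CH2Cl2, −78 → 0 °C
Reagents that add atoms: tert-butyldimethylsilyl trifluoromethanesulfonate, CC(C)(C)[Si](C)(C)OS(=O)(=O)C(F)(F)F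
Why: The silyl triflate silylates the hindered neopentylic alcohol at low temperature without touching the ketone, and the ether later serves as the steering group and protects C3.

Step 5
Reactants: 7 (7S)-7-[(tert-butyldimethylsilyl)oxy]-4,8,8-trimethyldec-9-en-3-one
Product: 9 (3S)-3-[(tert-butyldimethylsilyl)oxy]-2,2,6-trimethyl-7-oxononanal, via ozonide 8 (not isolated)
Conditions: O3, CH2Cl2, −78 °C; then PPh3, −78 → 23 °C
Reagents that add atoms: ozone, [O-][O+]=O
Why: Ozonolysis with reductive work-up cleaves the only alkene to the C5 aldehyde, which cannot enolize or eliminate because C4 is quaternary.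

Step 6
Reactants: 9 (3S)-3-[(tert-butyldimethylsilyl)oxy]-2,2,6-trimethyl-7-oxononanal
Product: 10 (2E,5S)-5-[(tert-butyldimethylsilyl)oxy]-4,4,8-trimethyl-9-oxoundec-2-enal
Conditions: Ph3P=CHCHO, toluene, 90 °C
Reagents that add atoms: (triphenylphosphoranylidene)acetaldehyde, O=CC=P(c1ccccc1)(c1ccccc1)c1ccccc1
Why: Wittig olefination with the stabilized formyl ylide should give the E-enal (C5=C6–C7) and leave the ketone untouched, since stabilized ylides do not react with ketones under these conditions.

Step 7
Reactants: 10 (2E,5S)-5-[(tert-butyldimethylsilyl)oxy]-4,4,8-trimethyl-9-oxoundec-2-enal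
Product: 13 3β-(TBS-oxy)-11-nordrim-7-en-9-one (5α-H; 10β-CH3), via keto aldehyde 11 (not isolated), via ketol 12 (not isolated)
Conditions: KOt-Bu (0.3 equiv), t-BuOH/THF 1:4, 0.02 M, 0 → 23 °C; then 50 °C
Reagents that add atoms: none
Why: Catalytic alkoxide equilibrates the ketone enolates; the more substituted C10 enolate adds 6-exo-trig (enolate exocyclic) to the enal β-carbon C5 and closes ring A through C5–C10, then the C8 enolate of the same ketone attacks the freed C7 aldehyde in a 6-exo-trig aldol and the ketol loses water (E1cB) to give the C7=C8 enone of ring B. The closest known reaction type is the Robinson-type Michael/aldol-condensation annulation of a ketone with an α,β-unsaturated aldehyde, here with both partners in one chain so that two rings form in one operation. C5 is set relative to C3 by a chair transition state with the C3 silyloxy group and the enal both equatorial (3,5-cis, 5α-H). C10 is set in the same chair: the small methyl, not the enolate carbon C9, takes the axial site facing the axial C4 methyl, which puts C9 and C6 trans-diequatorial and gives the trans ring fusion. The step needs regioselectivity (C10 over C8, secured by ring size, since C8 would need an eight- or ten-membered ring), chemoselectivity (the enal has no γ-hydrogen because C4 is quaternary) and facial selectivity (secured by the C3 stereocentre; this bias is expected to be modest, so the minor 3,5-trans diastereomer must be removed by chromatography here, because after the later oxidation at C3 it would become the enantiomer). The C4 gem-dimethyl group gives Thorpe–Ingold help for the congested C5–C10 bond.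

Step 8
Reactants: 13 3β-(TBS-oxy)-11-nordrim-7-en-9-one
Product: 14 7α,8α-epoxy-3β-(TBS-oxy)-11-nordriman-9-one
Conditions: H2O2 (30% aq.), NaOH, MeOH, 0 → 23 °C
Reagents that add atoms: hydrogen peroxide, OO
Why: In this Weitz–Scheffer epoxidation the hydroperoxide anion should add axially to C7 on the α-face and the enolate should close on the same face, away from the axial C10 methyl, giving the 7α,8α-epoxide.

Step 9
Reactants: 14 7α,8α-epoxy-3β-(TBS-oxy)-11-nordriman-9-one
Product: 16 3β-(TBS-oxy)-11-nordrim-8-en-7α-ol, via epoxy hydrazone 15 (not isolated)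
Conditions: N2H4·H2O, AcOH, MeOH, 0 → 23 °C
Reagents that add atoms: none
Why: In the Wharton transposition the C9 hydrazone opens the epoxide to a vinyl diazene that loses N2, which moves the alkene to C8=C9 (C9 now carries H) and keeps the C7–O bond, so the 7α configuration is retained.

Step 10
Reactants: 16 3β-(TBS-oxy)-11-nordrim-8-en-7α-ol
Product: 17 7α-[(tributylstannyl)methoxy]-3β-(TBS-oxy)-11-nordrim-8-ene
Conditions: KH, 18-crown-6 (cat.), THF, 0 °C; then Bu3SnCH2I, 0 → 23 °C
Reagents that add atoms: tributyl(iodomethyl)stannane, CCCC[Sn](CCCC)(CCCC)CI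
Why: Williamson etherification of the potassium alkoxide with the primary iodide installs the latent C11 carbanion on the 7α-oxygen without touching a stereocentre.

Step 11
Reactants: 17 7α-[(tributylstannyl)methoxy]-3β-(TBS-oxy)-11-nordrim-8-ene
Product: 19 3β-(TBS-oxy)-9βH-drim-7-en-11-ol, via lithiomethyl ether 18 (not isolated)
Conditions: n-BuLi, THF, −78 → −20 °C; then H2O
Reagents that add atoms: none
Why: In the Wittig–Still [2,3]-sigmatropic rearrangement, tin–lithium exchange gives an α-alkoxy organolithium that shifts suprafacially through a five-membered envelope from the pseudo-axial 7α-oxygen to the α-face of C9, so C11 arrives anti to the C10 methyl, the C9 hydrogen ends β and the alkene returns to C7=C8.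

Step 12
Reactants: 19 3β-(TBS-oxy)-9βH-drim-7-en-11-ol; 20 isofraxidin (7-hydroxy-6,8-dimethoxy-2H-chromen-2-one)
Product: 21 7-{[3β-(TBS-oxy)-9βH-drim-7-en-11-yl]oxy}-6,8-dimethoxy-2H-chromen-2-one
Conditions: PPh3, DIAD, toluene, 0 → 60 °C
Reagents that add atoms: none
Why: In the Mitsunobu etherification the acidic coumarin phenol displaces the primary alkoxyphosphonium at C11 by SN2, so no stereocentre is touched and the silyl ether and alkene are inert.

Step 13
Reactants: 21 7-{[3β-(TBS-oxy)-9βH-drim-7-en-11-yl]oxy}-6,8-dimethoxy-2H-chromen-2-one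
Product: 22 7-{[3β-hydroxy-9βH-drim-7-en-11-yl]oxy}-6,8-dimethoxy-2H-chromen-2-one
Conditions: HF·pyridine, THF, 0 → 23 °C
Reagents that add atoms: none
Why: Fluoride-driven Si–O cleavage frees the C3 alcohol under conditions that should spare the coumarin lactone, the aryl ether and the trisubstituted alkene.

Step 14
Reactants: 22 7-{[3β-hydroxy-9βH-drim-7-en-11-yl]oxy}-6,8-dimethoxy-2H-chromen-2-one
Product: 23 7-{[3-oxo-9βH-drim-7-en-11-yl]oxy}-6,8-dimethoxy-2H-chromen-2-one (target)
Conditions: Dess–Martin periodinane, CH2Cl2, 23 °C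
Reagents that add atoms: none
Why: Dess–Martin oxidation of the hindered secondary alcohol gives the C3 ketone under neutral conditions and removes the temporary C3 stereocentre, leaving C5, C9 and C10 as set.

**Compound list**

1 | pentan-3-one | CCC(=O)CC | starting material
2 | 2-(2-bromoethyl)-1,3-dioxolane | BrCCC1OCCO1 | starting material
3 | 6-(1,3-dioxolan-2-yl)-4-methylhexan-3-one (racemic) | CCC(=O)C(C)CCC1OCCO1 | intermediate
4 | 4-methyl-5-oxoheptanal (racemic) | CCC(=O)C(C)CCC=O | intermediate
5 | bis(isopinocampheyl)borinate ester of 6 (formed in the flask) | CCC(=O)C(C)CC[C@H](OB([C@H]1C[C@H]2C[C@@H]([C@@H]1C)C2(C)C)[C@H]1C[C@H]2C[C@@H]([C@@H]1C)C2(C)C)C(C)(C)C=C | intermediate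
6 | (7S)-7-hydroxy-4,8,8-trimethyldec-9-en-3-one (both C4 epimers) | CCC(=O)C(C)CC[C@H](O)C(C)(C)C=C | intermediate
7 | (7S)-7-[(tert-butyldimethylsilyl)oxy]-4,8,8-trimethyldec-9-en-3-one | CCC(=O)C(C)CC[C@H](O[Si](C)(C)C(C)(C)C)C(C)(C)C=C | intermediate
8 | (7S)-7-[(tert-butyldimethylsilyl)oxy]-4,8-dimethyl-8-(1,2,4-trioxolan-3-yl)nonan-3-one (ozonide, formed in the flask) | CCC(=O)C(C)CC[C@H](O[Si](C)(C)C(C)(C)C)C(C)(C)C1OCOO1 | intermediate
9 | (3S)-3-[(tert-butyldimethylsilyl)oxy]-2,2,6-trimethyl-7-oxononanal | CCC(=O)C(C)CC[C@H](O[Si](C)(C)C(C)(C)C)C(C)(C)C=O | intermediate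
10 | (2E,5S)-5-[(tert-butyldimethylsilyl)oxy]-4,4,8-trimethyl-9-oxoundec-2-enal | CCC(=O)C(C)CC[C@H](O[Si](C)(C)C(C)(C)C)C(C)(C)/C=C/C=O | intermediate
11 | 2-[3-(TBS-oxy)-2,2,6-trimethyl-6-propanoylcyclohexyl]acetaldehyde, ring A closed (drimane C3 S, 5α-H, 10β-CH3; formed in the flask) | CCC(=O)[C@@]1(C)CC[C@H](O[Si](C)(C)C(C)(C)C)C(C)(C)[C@@H]1CC=O | intermediate
12 | 3β-(TBS-oxy)-7-hydroxy-11-nordriman-9-one (C7 and C8 epimers; formed in the flask) | CC1C(O)C[C@H]2C(C)(C)[C@@H](O[Si](C)(C)C(C)(C)C)CC[C@]2(C)C1=O | intermediate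
13 | 3β-(TBS-oxy)-11-nordrim-7-en-9-one = 6-[(tert-butyldimethylsilyl)oxy]-2,5,5,8a-tetramethyl-4a,5,6,7,8,8a-hexahydronaphthalen-1(4H)-one (5α-H, 10β-CH3) | O=C1C(C)=CC[C@H]2C(C)(C)[C@@H](O[Si](C)(C)C(C)(C)C)CC[C@]12C | intermediate
14 | 7α,8α-epoxy-3β-(TBS-oxy)-11-nordriman-9-one | O=C1[C@]2(C)O[C@@H]2C[C@H]3C(C)(C)[C@@H](O[Si](C)(C)C(C)(C)C)CC[C@]13C | intermediate
15 | C9 hydrazone of 14 (formed in the flask) | NN=C1[C@]2(C)O[C@@H]2C[C@H]3C(C)(C)[C@@H](O[Si](C)(C)C(C)(C)C)CC[C@]13C | intermediate
16 | 3β-(TBS-oxy)-11-nordrim-8-en-7α-ol | CC1=C[C@@]2(C)CC[C@H](O[Si](C)(C)C(C)(C)C)C(C)(C)[C@@H]2C[C@H]1O | intermediate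
17 | 7α-[(tributylstannyl)methoxy]-3β-(TBS-oxy)-11-nordrim-8-ene | CC1=C[C@@]2(C)CC[C@H](O[Si](C)(C)C(C)(C)C)C(C)(C)[C@@H]2C[C@H]1OC[Sn](CCCC)(CCCC)CCCC | intermediate
18 | 7α-(lithiomethoxy)-3β-(TBS-oxy)-11-nordrim-8-ene (formed in the flask) | CC1=C[C@@]2(C)CC[C@H](O[Si](C)(C)C(C)(C)C)C(C)(C)[C@@H]2C[C@H]1OC[Li] | intermediate
19 | 3β-(TBS-oxy)-9βH-drim-7-en-11-ol (C11 α, pseudo-axial) | OC[C@@H]1C(C)=CC[C@H]2C(C)(C)[C@@H](O[Si](C)(C)C(C)(C)C)CC[C@]12C | intermediate
20 | isofraxidin (7-hydroxy-6,8-dimethoxy-2H-chromen-2-one) | COc1cc2ccc(=O)oc2c(OC)c1O | starting material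
21 | 7-{[3β-(TBS-oxy)-9βH-drim-7-en-11-yl]oxy}-6,8-dimethoxy-2H-chromen-2-one | COc1cc2ccc(=O)oc2c(OC)c1OC[C@@H]1C(C)=CC[C@H]2C(C)(C)[C@@H](O[Si](C)(C)C(C)(C)C)CC[C@]12C | intermediate
22 | 7-{[3β-hydroxy-9βH-drim-7-en-11-yl]oxy}-6,8-dimethoxy-2H-chromen-2-one | COc1cc2ccc(=O)oc2c(OC)c1OC[C@@H]1C(C)=CC[C@H]2C(C)(C)[C@@H](O)CC[C@]12C | intermediate
23 | 7-{[3-oxo-9βH-drim-7-en-11-yl]oxy}-6,8-dimethoxy-2H-chromen-2-one (CNP0127079.1) | COc1cc2ccc(=O)oc2c(OC)c1OC[C@@H]1C(C)=CC[C@H]2C(C)(C)C(=O)CC[C@]12C | target

**Step count and risks**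

Total step count: 14. Longest linear sequence: 14 steps (1 → 23); isofraxidin 20 enters in step 12.

Steps most likely to fail:

1. Step 7. The conjugate addition at the congested C5–C10 junction may be slow, so that intermolecular aldol condensation of the enal competes, and the facial bias from C3 may be only modest. Fallback: the two bond formations are separated and the nucleophile is changed to a neutral enol silane. Setting out from 10, TMSOTf and Et3N in CH2Cl2 at −78 °C give the tetrasubstituted silyl enol ether F1 (the only isomer that can reach C5), which undergoes TMSOTf-promoted intramolecular Mukaiyama–Michael addition through an open transition state. Aqueous work-up gives keto aldehyde 11, which is now isolated and freed from its diastereomers at the monocyclic stage. Pyrrolidinium acetate in benzene at reflux then closes ring B by aldol condensation, and the sequence comes back to the route at 13.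

2. Step 9. Hydrazone formation at the neopentylic C9 carbonyl may be sluggish, and the diazene intermediates may be diverted by over-reduction or pyrazoline formation. Fallback: a radical epoxide fragmentation replaces the hydrazine chemistry. Setting out from 14, NaBH4 in MeOH gives the epoxy alcohol F2, and 1,1'-thiocarbonyldiimidazole gives the thiocarbonylimidazolide F3. Bu3SnH and AIBN in benzene at 80 °C generate the C9 radical, which opens the epoxide at C8–O; the resulting C7 alkoxy radical is reduced to the 7α-alcohol with the C8=C9 alkene, and the sequence comes back to the route at 16.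

3. Step 11. A competing [1,2]-shift or premature protonation of the α-alkoxy organolithium may occur because the C9 terminus is neopentylic. Fallback: a copper-mediated syn-SN2' substitution replaces the sigmatropic shift. Setting out from 16, PhNCO gives the N-phenylcarbamate F4. Deprotonation with MeLi, then CuI and (i-PrO)Me2SiCH2MgCl in THF deliver the silylmethyl group to C9 on the face of the carbamate (α) with alkene shift to C7=C8, giving the silane F5. Tamao oxidation (H2O2, KF, KHCO3, THF/MeOH) converts the C–Si bond into the C11 alcohol, and the sequence comes back to the route at 19.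

**Further compounds**

F1 | step 7 | (2E,5S)-5-[(tert-butyldimethylsilyl)oxy]-4,4,8-trimethyl-9-[(trimethylsilyl)oxy]undeca-2,8-dienal | CCC(O[Si](C)(C)C)=C(C)CC[C@H](O[Si](C)(C)C(C)(C)C)C(C)(C)/C=C/C=O
F2 | step 9 | 7α,8α-epoxy-3β-(TBS-oxy)-11-nordriman-9-ol (C9 epimers) | OC1[C@]2(C)O[C@@H]2C[C@H]3C(C)(C)[C@@H](O[Si](C)(C)C(C)(C)C)CC[C@]13C
F3 | step 9 | O-[7α,8α-epoxy-3β-(TBS-oxy)-11-nordriman-9-yl] 1H-imidazole-1-carbothioate | S=C(OC1[C@]2(C)O[C@@H]2C[C@H]3C(C)(C)[C@@H](O[Si](C)(C)C(C)(C)C)CC[C@]13C)n1ccnc1
F4 | step 11 | 3β-(TBS-oxy)-11-nordrim-8-en-7α-yl N-phenylcarbamate | CC1=C[C@@]2(C)CC[C@H](O[Si](C)(C)C(C)(C)C)C(C)(C)[C@@H]2C[C@H]1OC(=O)Nc1ccccc1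
F5 | step 11 | 11-[isopropoxy(dimethyl)silyl]-3β-(TBS-oxy)-9βH-drim-7-ene | CC(C)O[Si](C)(C)C[C@@H]1C(C)=CC[C@H]2C(C)(C)[C@@H](O[Si](C)(C)C(C)(C)C)CC[C@]12C
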